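## Retrosynthetic overview

1. The target, (3R,5S)-5-[5-(2,5-dihydroxyphenyl)furan-3-yl]-3,8-dimethylnon-7-enoic acid, comes from one-pot saponification of its methyl ester bis-pivalate. The aryl–furan bond comes from Suzuki coupling of a furan-2-yl boronate with O,O-dipivaloyl bromohydroquinone. The boronate comes from sterically controlled Ir C–H borylation of the 3-alkylfuran.
2. The C7=C8 prenyl alkene comes from an isopropylidene Wittig reaction on a C-7 aldehyde. That aldehyde derives from a tert-butyl ester orthogonal to the C-1 methyl ester.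
3. The C5–furyl bond and C-5 (S) come from Rh/(R)-BINAP 1,4-addition of furan-3-ylboronic acid to an E-enoate. The C5=C6 bond of that enoate is made by a stabilised Wittig reaction.
4. C-3 (R) is the first stereocentre. It comes from carboxylesterase (pig liver esterase) desymmetrisation of prochiral dimethyl 3-methylglutarate, followed by conversion of the acid into an aldehyde.
5. No ring is built. The furan is brought in intact first (step 5) and the benzene ring second (step 12).

Assumption: the five achiral building blocks (dimethyl 3-methylglutarate, tert-butyl (triphenylphosphoranylidene)acetate, furan-3-ylboronic acid, isopropyltriphenylphosphonium iodide, bromohydroquinone) are taken as catalogue chemicals. C-1 to C-9 denote the nonenoic acid chain of the target.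

## Route

**Step 1**
Reactants: 1 dimethyl 3-methylpentanedioate
Product: 2 (3R)-5-methoxy-3-methyl-5-oxopentanoic acid
Conditions: pig liver esterase (carboxylesterase, serine hydrolase, EC 3.1.1.1), 0.1 M phosphate buffer pH 7.0/MeOH 4:1, −10 °C, pH-stat 1 M NaOH (1.0 equiv); then 2 M HCl to pH 2
Reagents that add atoms: water, O
Why: Enzymatic desymmetrisation of a prochiral diester, in which the carboxylesterase hydrolyses only the pro-S ester arm and stops at the mono-acid, so C-3 is set as R (about 95–97 % ee under the cold aqueous-methanol protocol).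

**Step 2**
Reactants: 2 (3R)-5-methoxy-3-methyl-5-oxopentanoic acid
Product: 3 methyl (3R)-5-hydroxy-3-methylpentanoate
Conditions: BH3·SMe2 (1.2 equiv), THF, −10 °C to rt; then H2O; used at once
Reagents that add atoms: none
Why: Chemoselective borane reduction, in which the free acid is reduced via its acyloxyborane much faster than the methyl ester, the stereocentre is untouched, and neutral handling avoids lactonisation.

**Step 3**
Reactants: 3 methyl (3R)-5-hydroxy-3-methylpentanoate
Product: 4 methyl (3R)-3-methyl-5-oxopentanoate
Conditions: Dess–Martin periodinane (1.2 equiv), pyridine (3 equiv), CH2Cl2, 0 °C to rt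
Reagents that add atoms: none
Why: Dess–Martin oxidation stops at the aldehyde under buffered conditions, and the stereocentre is β to both carbonyls so it cannot epimerise.

**Step 4**
Reactants: 4 methyl (3R)-3-methyl-5-oxopentanoate; 5 tert-butyl (triphenyl-λ5-phosphanylidene)acetate
Product: 6 1-tert-butyl 7-methyl (2E,5R)-5-methylhept-2-enedioate
Conditions: CH2Cl2, rt, 12 h
Reagents that add atoms: none
Why: Wittig olefination with a stabilised ylide gives the E-enoate (>20:1) without touching the methyl ester, and the bulky tert-butyl ester raises the selectivity of the next step and is orthogonal to the methyl ester.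

**Step 5**
Reactants: 6 1-tert-butyl 7-methyl (2E,5R)-5-methylhept-2-enedioate; 7 furan-3-ylboronic acid (2 equiv)
Product: 8 1-tert-butyl 7-methyl (3S,5R)-3-(furan-3-yl)-5-methylheptanedioate
Conditions: [Rh(nbd)2]BF4 (3 mol %), (R)-BINAP (3.3 mol %), Et3N (1 equiv), 1,4-dioxane/H2O 8:1, 30–40 °C, 24 h
Reagents that add atoms: none
Why: Hayashi–Miyaura rhodium-catalysed asymmetric 1,4-addition, in which the (R)-BINAP–Rh–furyl species adds to the α-re face of the E-enoate (the same sense as (R)-BINAP with a crotonate giving the (S)-3-arylbutanoate), so the furyl-bearing centre is set as S under catalyst control and the few per cent of ent-6 becomes a removable diastereomer.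

**Step 6**
Reactants: 8 1-tert-butyl 7-methyl (3S,5R)-3-(furan-3-yl)-5-methylheptanedioate
Product: 10 (3S,5R)-3-(furan-3-yl)-7-methoxy-5-methyl-7-oxoheptanoic acid, via trimethylsilyl ester 9 (not isolated)
Conditions: TMSOTf (2.5 equiv), 2,6-lutidine (3.5 equiv), CH2Cl2, 0 °C to rt; then pH 4 aqueous buffer
Reagents that add atoms: trimethylsilyl trifluoromethanesulfonate, C[Si](C)(C)OS(=O)(=O)C(F)(F)F (its Me3Si group sits only in 9 and is lost again on work-up)
Why: Silyl-triflate-mediated tert-butyl ester cleavage (loss of isobutene, then hydrolysis of the silyl ester) runs in a lutidine-buffered medium, so the acid-sensitive furan is neither protonated nor tert-butylated and the methyl ester stays.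

**Step 7**
Reactants: 10 (3S,5R)-3-(furan-3-yl)-7-methoxy-5-methyl-7-oxoheptanoic acid
Product: 11 methyl (3R,5S)-5-(furan-3-yl)-7-hydroxy-3-methylheptanoate
Conditions: BH3·SMe2 (1.5 equiv), THF, 0 °C to rt; then H2O
Reagents that add atoms: none
Why: Chemoselective borane reduction of the acid in the presence of the methyl ester and the furan, with minor diastereomers removed by chromatography at this polar alcohol stage.

**Step 8**
Reactants: 11 methyl (3R,5S)-5-(furan-3-yl)-7-hydroxy-3-methylheptanoate
Product: 12 methyl (3R,5S)-5-(furan-3-yl)-3-methyl-7-oxoheptanoate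
Conditions: Dess–Martin periodinane (1.2 equiv), pyridine (3 equiv), CH2Cl2, 0 °C to rt
Reagents that add atoms: none
Why: Dess–Martin oxidation is mild enough for the furan, and C-5 is β to the new aldehyde so it is configurationally safe.

**Step 9**
Reactants: 12 methyl (3R,5S)-5-(furan-3-yl)-3-methyl-7-oxoheptanoate; 13 isopropyltriphenylphosphonium iodide (1.6 equiv)
Product: 15 methyl (3R,5S)-5-(furan-3-yl)-3,8-dimethylnon-7-enoate, via isopropylidenetriphenylphosphorane 14 (not isolated)
Conditions: 13, n-BuLi (1.5 equiv), THF, 0 °C, 30 min; then 12, −78 °C to 0 °C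
Reagents that add atoms: none
Why: Wittig olefination with the non-stabilised isopropylidene ylide reacts with the aldehyde far faster than with the methyl ester at low temperature and gives the trisubstituted prenyl alkene with no geometric or positional ambiguity.

**Step 10**
Reactants: 15 methyl (3R,5S)-5-(furan-3-yl)-3,8-dimethylnon-7-enoate
Product: 16 methyl (3R,5S)-3,8-dimethyl-5-[5-(4,4,5,5-tetramethyl-1,3,2-dioxaborolan-2-yl)furan-3-yl]non-7-enoate
Conditions: [Ir(OMe)(cod)]2 (1.5 mol %), dtbpy (3 mol %), B2pin2 (1.0 equiv), MTBE, rt, 2–6 h; short silica plug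
Reagents that add atoms: bis(pinacolato)diboron, CC1(C)OB(OC1(C)C)B1OC(C)(C)C(C)(C)O1
Why: Iridium-catalysed aromatic C–H borylation (Ishiyama–Miyaura–Hartwig) is sterically governed, so of the two furan α-C–H bonds only the one remote from the branched sec-alkyl group reacts, and the ester and the trisubstituted alkene are inert at room temperature.

**Step 11**
Reactants: 17 2-bromobenzene-1,4-diol
Product: 18 2-bromo-1,4-phenylene bis(2,2-dimethylpropanoate)
Conditions: PivCl (2.4 equiv), Et3N (3 equiv), DMAP (5 mol %), CH2Cl2, 0 °C to rt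
Reagents that add atoms: pivaloyl chloride, CC(C)(C)C(=O)Cl
Why: DMAP-catalysed O-acylation masks the oxidation-prone hydroquinone as hindered esters that make the bromide a better oxidative-addition partner and can be removed later by base alone.

**Step 12**
Reactants: 16 methyl (3R,5S)-3,8-dimethyl-5-[5-(4,4,5,5-tetramethyl-1,3,2-dioxaborolan-2-yl)furan-3-yl]non-7-enoate; 18 2-bromo-1,4-phenylene bis(2,2-dimethylpropanoate)
Product: 19 methyl (3R,5S)-5-{5-[2,5-bis(2,2-dimethylpropanoyloxy)phenyl]furan-3-yl}-3,8-dimethylnon-7-enoate
Conditions: XPhos Pd G3 (3 mol %), K3PO4 (2 equiv, degassed 0.5 M aq), THF, 40 °C, 2–4 h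
Reagents that add atoms: none
Why: Suzuki–Miyaura coupling with a fast-activating biarylphosphine precatalyst at 40 °C outruns protodeboronation of the 2-furylboronate, the phosphate base spares the hindered pivalates and the methyl ester, and any partly deacylated material converges in the last step.

**Step 13**
Reactants: 19 methyl (3R,5S)-5-{5-[2,5-bis(2,2-dimethylpropanoyloxy)phenyl]furan-3-yl}-3,8-dimethylnon-7-enoate
Product: 20 (3R,5S)-5-[5-(2,5-dihydroxyphenyl)furan-3-yl]-3,8-dimethylnon-7-enoic acid
Conditions: LiOH·H2O (10 equiv), degassed THF/H2O 2:1, Ar, 40 °C, 12 h; then cold degassed 1 M HCl to pH 3, EtOAc extraction, aq Na2S2O4 wash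
Reagents that add atoms: lithium hydroxide, [Li+].[OH-]
Why: Global saponification cleaves both aryl pivalates and the methyl ester without strong acid or fluoride, so the prenyl alkene cannot cyclise onto the furan, neither non-enolisable stereocentre is touched, and exclusion of air keeps the hydroquinone from oxidising to the quinone.

## Compound list

1 | dimethyl 3-methylpentanedioate | COC(=O)CC(C)CC(=O)OC | starting material
2 | (3R)-5-methoxy-3-methyl-5-oxopentanoic acid | OC(=O)C[C@@H](C)CC(=O)OC | intermediate
3 | methyl (3R)-5-hydroxy-3-methylpentanoate | OCC[C@@H](C)CC(=O)OC | intermediate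
4 | methyl (3R)-3-methyl-5-oxopentanoate | O=CC[C@@H](C)CC(=O)OC | intermediate
5 | tert-butyl (triphenyl-λ5-phosphanylidene)acetate | CC(C)(C)OC(=O)C=P(c1ccccc1)(c1ccccc1)c1ccccc1 | starting material
6 | 1-tert-butyl 7-methyl (2E,5R)-5-methylhept-2-enedioate | CC(C)(C)OC(=O)/C=C/C[C@@H](C)CC(=O)OC | intermediate
7 | furan-3-ylboronic acid | OB(O)c1ccoc1 | starting material
8 | 1-tert-butyl 7-methyl (3S,5R)-3-(furan-3-yl)-5-methylheptanedioate | CC(C)(C)OC(=O)C[C@H](C[C@@H](C)CC(=O)OC)c1ccoc1 | intermediate
9 | 7-methyl 1-trimethylsilyl (3S,5R)-3-(furan-3-yl)-5-methylheptanedioate (not isolated) | C[Si](C)(C)OC(=O)C[C@H](C[C@@H](C)CC(=O)OC)c1ccoc1 | intermediate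
10 | (3S,5R)-3-(furan-3-yl)-7-methoxy-5-methyl-7-oxoheptanoic acid | OC(=O)C[C@H](C[C@@H](C)CC(=O)OC)c1ccoc1 | intermediate
11 | methyl (3R,5S)-5-(furan-3-yl)-7-hydroxy-3-methylheptanoate | OCC[C@H](C[C@@H](C)CC(=O)OC)c1ccoc1 | intermediate
12 | methyl (3R,5S)-5-(furan-3-yl)-3-methyl-7-oxoheptanoate | O=CC[C@H](C[C@@H](C)CC(=O)OC)c1ccoc1 | intermediate
13 | isopropyltriphenylphosphonium iodide | CC(C)[P+](c1ccccc1)(c1ccccc1)c1ccccc1.[I-] | starting material
14 | isopropylidenetriphenylphosphorane (not isolated) | CC(C)=P(c1ccccc1)(c1ccccc1)c1ccccc1 | intermediate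
15 | methyl (3R,5S)-5-(furan-3-yl)-3,8-dimethylnon-7-enoate | CC(C)=CC[C@H](C[C@@H](C)CC(=O)OC)c1ccoc1 | intermediate
16 | methyl (3R,5S)-3,8-dimethyl-5-[5-(4,4,5,5-tetramethyl-1,3,2-dioxaborolan-2-yl)furan-3-yl]non-7-enoate | CC(C)=CC[C@H](C[C@@H](C)CC(=O)OC)c1coc(B2OC(C)(C)C(C)(C)O2)c1 | intermediate
17 | 2-bromobenzene-1,4-diol (bromohydroquinone) | Oc1ccc(O)c(Br)c1 | starting material
18 | 2-bromo-1,4-phenylene bis(2,2-dimethylpropanoate) | CC(C)(C)C(=O)Oc1ccc(OC(=O)C(C)(C)C)c(Br)c1 | intermediate
19 | methyl (3R,5S)-5-{5-[2,5-bis(2,2-dimethylpropanoyloxy)phenyl]furan-3-yl}-3,8-dimethylnon-7-enoate | CC(C)=CC[C@H](C[C@@H](C)CC(=O)OC)c1coc(-c2cc(OC(=O)C(C)(C)C)ccc2OC(=O)C(C)(C)C)c1 | intermediate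
20 | (3R,5S)-5-[5-(2,5-dihydroxyphenyl)furan-3-yl]-3,8-dimethylnon-7-enoic acid | CC(C)=CC[C@H](C[C@@H](C)CC(=O)O)c1coc(-c2cc(O)ccc2O)c1 | target

## Step count

Total step count: 13.
Longest linear sequence: 12 (steps 1–10, 12, 13). Step 11 is a one-step side branch.

## Steps most likely to fail and their fallbacks

**Step 5.** The heteroarylboronic acid may protodeboronate, or the bulky enoate may react slowly or with too low a diastereomer ratio. The fallback sets the same centre by C–H instead of C–C bond formation. It sets out from 2 and comes back at 8. Oxalyl chloride with catalytic DMF turns 2 into the acid chloride methyl (3S)-5-chloro-3-methyl-5-oxopentanoate F1; the descriptor changes only because of CIP priorities. Anhydrous acyl-Suzuki coupling of this chloride with 7 (Pd(PPh3)4, Cs2CO3, toluene) gives the ketone methyl (3R)-5-(furan-3-yl)-3-methyl-5-oxopentanoate F2. Horner–Wadsworth–Emmons olefination with tert-butyl diethylphosphonoacetate (NaH, THF), followed by separation of the geometric isomers, gives 1-tert-butyl 7-methyl (2E,5R)-3-(furan-3-yl)-5-methylhept-2-enedioate F3. Copper-hydride-catalysed asymmetric conjugate reduction (Cu(OAc)2, DTBM-SEGPHOS, PMHS, t-BuOH, toluene) then delivers 8. The ligand antipode is fixed by a test run against authentic 8.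

**Step 6.** The tert-butyl ester must be removed next to an acid-sensitive, easily alkylated furan. The fallback swaps the ester so that it is removed by neutral hydrogenolysis before any alkene is present. It sets out from 4 and comes back at 10. Wittig reaction of 4 with benzyl (triphenylphosphoranylidene)acetate gives 1-benzyl 7-methyl (2E,5R)-5-methylhept-2-enedioate F4. The same Rh/(R)-BINAP addition of 7 gives 1-benzyl 7-methyl (3S,5R)-3-(furan-3-yl)-5-methylheptanedioate F5. Brief hydrogenolysis (H2 1 atm, 10 % Pd/C, EtOAc, monitored closely to spare the furan) gives 10.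

**Step 10.** The risks are the regioselectivity between the two furan α-positions, side reactions at the alkene, and handling of the labile boronate. The fallback skips the boron chemistry altogether. It sets out from 15 (together with 18) and comes back at 19. It is a palladium-catalysed direct C–H arylation by concerted metalation–deprotonation (Pd(OAc)2, KOAc, DMA, 120 °C). The ortho-substituted bromide 18 and the branched alkyl group together steer arylation to the unhindered α-position. This fallback makes no new compound (F0).

## Further compounds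

F1 | step 5 | methyl (3S)-5-chloro-3-methyl-5-oxopentanoate | ClC(=O)C[C@@H](C)CC(=O)OC
F2 | step 5 | methyl (3R)-5-(furan-3-yl)-3-methyl-5-oxopentanoate | O=C(C[C@@H](C)CC(=O)OC)c1ccoc1
F3 | step 5 | 1-tert-butyl 7-methyl (2E,5R)-3-(furan-3-yl)-5-methylhept-2-enedioate | CC(C)(C)OC(=O)/C=C(\C[C@@H](C)CC(=O)OC)c1ccoc1
F4 | step 6 | 1-benzyl 7-methyl (2E,5R)-5-methylhept-2-enedioate | O=C(OCc1ccccc1)/C=C/C[C@@H](C)CC(=O)OC
F5 | step 6 | 1-benzyl 7-methyl (3S,5R)-3-(furan-3-yl)-5-methylheptanedioate | O=C(OCc1ccccc1)C[C@H](C[C@@H](C)CC(=O)OC)c1ccoc1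
F0 | step 10 | none | none
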